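The target is disconnected in ring C. The pyranone carbonyl C4 is bonded only to C4a of ring A and to C3, a one-carbon unit that carbon monoxide can supply. 4-Ethynylanisole delivers C2, C3 and ring B, and a phenol oxygen becomes O1. One palladium-catalysed carbonylative coupling–cyclisation therefore makes C4a–C4, C4–C3 and O1–C2 and closes the pyranone. Its precursor is a hexasubstituted benzene, 3,5-bis(benzyloxy)-2-iodo-4,6-dimethoxyphenol, with iodine on the future C4a. It is reached from syringol through a 4,6-dibromide whose bromines are replaced by oxygen one at a time, so the C5 and O1 oxygens are never equivalent and no statistical monobenzylation arises. C3 hydroxylation, methylation and hydrogenolysis complete the route.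

Key step: step 7

Remark: the target has no stereocentre and no stereogenic double bond, so it is achiral; there is no enantiomer to select and no step needs stereocontrol. Flavone numbering is used for ring positions.

Step 1
Reactants: 1 syringol (2,6-dimethoxyphenol)
Product: 2 2-(benzyloxy)-1,3-dimethoxybenzene
Conditions: BnBr, K2CO3, DMF, 60 °C
Reagents that add atoms: benzyl bromide, BrCc1ccccc1
Why: Williamson ether synthesis, in which the acidic phenoxide of 1 is alkylated by the reactive benzylic bromide, and capping this oxygen (the future C7 oxygen) also removes the para-directing free phenol before the bromination.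

Step 2
Reactants: 2 2-(benzyloxy)-1,3-dimethoxybenzene
Product: 3 3-(benzyloxy)-1,5-dibromo-2,4-dimethoxybenzene (the 4,6-dibromide of 2)
Conditions: NBS (2.1 equiv), MeCN, 0 °C → rt, dark
Reagents that add atoms: N-bromosuccinimide, O=C1CCC(=O)N1Br
Why: Electrophilic aromatic bromination by the ionic NBS pathway, in which each bromine enters ortho to one methoxy group and para to the other, whereas C5 is para only to the central benzyloxy group that its two neighbours twist out of conjugation, so the 4,6-pattern typical of pyrogallol trialkyl ethers is expected.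

Step 3
Reactants: 3 3-(benzyloxy)-1,5-dibromo-2,4-dimethoxybenzene
Product: 6 3-(benzyloxy)-5-bromo-2,4-dimethoxyphenol, via aryllithium 4 (not isolated), via dimethyl arylboronate 5 (not isolated)
Conditions: n-BuLi (1.05 equiv), THF, −78 °C; B(OMe)3, −78 °C → rt; AcOH, 30% H2O2, 0 °C → rt
Reagents that add atoms: hydrogen peroxide, OO (phenol oxygen of 6); n-butyllithium, [Li]CCCC (lithium of 4 only); trimethyl borate, COB(OC)OC (boron unit of 5 only)
Why: Bromine–lithium exchange, borylation and peroxide oxidation (ipso-hydroxylation), in which one equivalent of n-BuLi exchanges only one of the two equivalent bromines because a second exchange on an aryllithium is strongly disfavoured, the surviving bromine is meta to lithium so no aryne can form, and the C–B to C–O migration places oxygen exactly where bromine stood.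

Step 4
Reactants: 6 3-(benzyloxy)-5-bromo-2,4-dimethoxyphenol
Product: 7 1,3-bis(benzyloxy)-5-bromo-2,4-dimethoxybenzene
Conditions: BnBr, K2CO3, DMF, rt → 50 °C
Reagents that add atoms: benzyl bromide, BrCc1ccccc1
Why: Williamson ether synthesis on the only free hydroxyl group, which fixes the benzyl ether of the future C5 oxygen without any selection between equivalent sites.

Step 5
Reactants: 7 1,3-bis(benzyloxy)-5-bromo-2,4-dimethoxybenzene
Product: 10 3,5-bis(benzyloxy)-2,4-dimethoxyphenol, via aryllithium 8 (not isolated), via dimethyl arylboronate 9 (not isolated)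
Conditions: n-BuLi (1.1 equiv), THF, −78 °C; B(OMe)3, −78 °C → rt; AcOH, 30% H2O2, 0 °C
Reagents that add atoms: hydrogen peroxide, OO (phenol oxygen of 10); n-butyllithium, [Li]CCCC (lithium of 8 only); trimethyl borate, COB(OC)OC (boron unit of 9 only)
Why: The same bromine–lithium exchange, borylation and oxidation as in step 3, since aryl benzyl ethers tolerate n-BuLi at −78 °C over the short exchange time and the acetic acid-buffered peroxide spares the electron-rich ring.

Step 6
Reactants: 10 3,5-bis(benzyloxy)-2,4-dimethoxyphenol
Product: 11 3,5-bis(benzyloxy)-2-iodo-4,6-dimethoxyphenol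
Conditions: NIS (1.0 equiv), MeCN, −10 → 0 °C, dark
Reagents that add atoms: N-iodosuccinimide, O=C1CCC(=O)N1I
Why: Electrophilic aromatic iodination of a phenol whose single C–H is ortho to the hydroxyl group, ortho to one benzyloxy group and para to the other, so one equivalent of NIS at low temperature can only deliver 11.

Step 7
Reactants: 11 3,5-bis(benzyloxy)-2-iodo-4,6-dimethoxyphenol; 12 4-ethynylanisole; 13 carbon monoxide
Product: 16 5,7-bis(benzyloxy)-6,8,4'-trimethoxyflavone, via hydroxyaryl ynone 14 (not isolated), via diethylamino enaminone 15 (not isolated)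
Conditions: Pd(OAc)2 (5 mol %), BuPAd2 (cataCXium A, 12 mol %), CO (10 bar), 12 (1.3 equiv), Et2NH (5 equiv), DMF, 90 °C, no copper
Reagents that add atoms: carbon monoxide (13), [C-]#[O+]; 4-ethynylanisole (12), C#Cc1ccc(OC)cc1; diethylamine, CCNCC (held only in intermediate 15 and released on ring closure)
Why: Pd(0) inserts into the C–I bond of 11, migratory insertion of CO gives the aroylpalladium species, and amine-assisted alkynylation with 12 followed by reductive elimination forms C4a–C4 and C4–C3 in ynone 14. Diethylamine then undergoes aza-Michael addition to 14 to give enaminone 15, whose β-carbon (future C2) is attacked by the neighbouring phenol oxygen with expulsion of the amine, which forms O1–C2. The closest known reaction type is the palladium-catalysed carbonylative Sonogashira coupling–cyclisation of 2-iodophenols, carbon monoxide and terminal alkynes to flavones. The single new ring, the pyranone, closes in a net 6-endo mode (addition–elimination on the enaminone), and no stereocentre is created. Three selectivities are needed: six- over five-membered closure, secured because the amine has already made the carbon next to ring B the only electrophilic site; carbonylative over direct coupling, secured by CO pressure, the absence of copper and the fast CO insertion of an electron-rich aryl–Pd bond; and alkynylation over aminocarbonylation, helped by the two ortho substituents that shield the acyl carbon from the bulkier amine. Positional ambiguity does not exist because 11 has one free hydroxyl group and one C–I bond, and the bulky, electron-rich phosphine is chosen to drive oxidative addition at this crowded, electron-rich carbon.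

Step 8
Reactants: 16 5,7-bis(benzyloxy)-6,8,4'-trimethoxyflavone
Product: 19 5,7-bis(benzyloxy)-3-hydroxy-6,8,4'-trimethoxyflavone, via 3-lithioflavone 17 (not isolated), via flavon-3-ylboronate 18 (not isolated)
Conditions: LDA (commercial solution, 1.5 equiv), THF, −78 °C; B(OMe)3 (3 equiv), −78 → 0 °C; AcOH, 30% H2O2, 0 °C → rt
Reagents that add atoms: hydrogen peroxide, OO (3-OH oxygen of 19); lithium diisopropylamide, [Li]N(C(C)C)C(C)C (lithium of 17 only); trimethyl borate, COB(OC)OC (boron unit of 18 only)
Why: C3 lithiation of a flavone followed by borylation and peroxide oxidation, in which H3 is the most acidic C–H (vinylic and next to the lithium-chelating C4 carbonyl), the anion is trapped by the borate at −78 °C before the ring can open, and oxidative 1,2-migration converts C3–B into C3–OH.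

Step 9
Reactants: 19 5,7-bis(benzyloxy)-3-hydroxy-6,8,4'-trimethoxyflavone
Product: 20 5,7-bis(benzyloxy)-3,6,8,4'-tetramethoxyflavone
Conditions: MeI, K2CO3, acetone, reflux
Reagents that add atoms: iodomethane, CI
Why: Williamson-type O-methylation of the only free hydroxyl group, the acidic enolic 3-OH, while every other oxygen is capped.

Step 10
Reactants: 20 5,7-bis(benzyloxy)-3,6,8,4'-tetramethoxyflavone
Product: 21 5,7-dihydroxy-3,6,8,4'-tetramethoxyflavone
Conditions: H2 (1 atm), 10% Pd/C, EtOAc–MeOH, rt
Reagents that add atoms: none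
Why: Catalytic hydrogenolysis of both aryl benzyl ethers under one atmosphere of hydrogen, conditions that leave the methyl ethers and the tetrasubstituted, conjugated C2=C3 bond of a 3-methoxyflavone untouched.

Compound list
1 | syringol (2,6-dimethoxyphenol) | COc1cccc(OC)c1O | starting material
2 | 2-(benzyloxy)-1,3-dimethoxybenzene | COc1cccc(OC)c1OCc1ccccc1 | intermediate
3 | 3-(benzyloxy)-1,5-dibromo-2,4-dimethoxybenzene | COc1c(Br)cc(Br)c(OC)c1OCc1ccccc1 | intermediate
4 | [3-(benzyloxy)-5-bromo-2,4-dimethoxyphenyl]lithium | [Li]c1cc(Br)c(OC)c(OCc2ccccc2)c1OC | intermediate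
5 | dimethyl [3-(benzyloxy)-5-bromo-2,4-dimethoxyphenyl]boronate | COB(OC)c1cc(Br)c(OC)c(OCc2ccccc2)c1OC | intermediate
6 | 3-(benzyloxy)-5-bromo-2,4-dimethoxyphenol | Oc1cc(Br)c(OC)c(OCc2ccccc2)c1OC | intermediate
7 | 1,3-bis(benzyloxy)-5-bromo-2,4-dimethoxybenzene | COc1c(Br)cc(OCc2ccccc2)c(OC)c1OCc1ccccc1 | intermediate
8 | [3,5-bis(benzyloxy)-2,4-dimethoxyphenyl]lithium | [Li]c1cc(OCc2ccccc2)c(OC)c(OCc2ccccc2)c1OC | intermediate
9 | dimethyl [3,5-bis(benzyloxy)-2,4-dimethoxyphenyl]boronate | COB(OC)c1cc(OCc2ccccc2)c(OC)c(OCc2ccccc2)c1OC | intermediate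
10 | 3,5-bis(benzyloxy)-2,4-dimethoxyphenol | Oc1cc(OCc2ccccc2)c(OC)c(OCc2ccccc2)c1OC | intermediate
11 | 3,5-bis(benzyloxy)-2-iodo-4,6-dimethoxyphenol | Oc1c(I)c(OCc2ccccc2)c(OC)c(OCc2ccccc2)c1OC | intermediate
12 | 4-ethynylanisole | C#Cc1ccc(OC)cc1 | starting material
13 | carbon monoxide | [C-]#[O+] | starting material
14 | 1-[2,4-bis(benzyloxy)-6-hydroxy-3,5-dimethoxyphenyl]-3-(4-methoxyphenyl)prop-2-yn-1-one | COc1ccc(C#CC(=O)c2c(O)c(OC)c(OCc3ccccc3)c(OC)c2OCc2ccccc2)cc1 | intermediate
15 | (E)-1-[2,4-bis(benzyloxy)-6-hydroxy-3,5-dimethoxyphenyl]-3-(diethylamino)-3-(4-methoxyphenyl)prop-2-en-1-one (push–pull alkene, geometry labile and without consequence) | CCN(CC)/C(=C/C(=O)c1c(O)c(OC)c(OCc2ccccc2)c(OC)c1OCc1ccccc1)c1ccc(OC)cc1 | intermediate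
16 | 5,7-bis(benzyloxy)-6,8,4'-trimethoxyflavone | COc1ccc(-c2cc(=O)c3c(OCc4ccccc4)c(OC)c(OCc4ccccc4)c(OC)c3o2)cc1 | intermediate
17 | 5,7-bis(benzyloxy)-3-lithio-6,8,4'-trimethoxyflavone | [Li]c1c(-c2ccc(OC)cc2)oc2c(OC)c(OCc3ccccc3)c(OC)c(OCc3ccccc3)c2c1=O | intermediate
18 | dimethyl [5,7-bis(benzyloxy)-6,8,4'-trimethoxyflavon-3-yl]boronate | COB(OC)c1c(-c2ccc(OC)cc2)oc2c(OC)c(OCc3ccccc3)c(OC)c(OCc3ccccc3)c2c1=O | intermediate
19 | 5,7-bis(benzyloxy)-3-hydroxy-6,8,4'-trimethoxyflavone | COc1ccc(-c2oc3c(OC)c(OCc4ccccc4)c(OC)c(OCc4ccccc4)c3c(=O)c2O)cc1 | intermediate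
20 | 5,7-bis(benzyloxy)-3,6,8,4'-tetramethoxyflavone | COc1ccc(-c2oc3c(OC)c(OCc4ccccc4)c(OC)c(OCc4ccccc4)c3c(=O)c2OC)cc1 | intermediate
21 | 5,7-dihydroxy-3,6,8,4'-tetramethoxyflavone (achiral) | COc1ccc(-c2oc3c(OC)c(O)c(OC)c(O)c3c(=O)c2OC)cc1 | target

Total step count: 10. Longest linear sequence: 10 steps (1 → 21); 12 and 13 enter in step 7.

Steps most likely to fail

Step 7. Oxidative addition at the crowded, electron-rich C–I bond may be too slow. Hydrodeiodination, CO-free alkynylation with five-membered closure, or interception of the acylpalladium by the amine could then take over. The fallback replaces palladium and CO by a stepwise organometallic acylation. It sets out from 11 and 12 and comes back at 14, and from there at 16.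
- The phenol of 11 is masked (MOMCl, iPr2NEt, CH2Cl2) as 1,3-bis(benzyloxy)-4-iodo-2,6-dimethoxy-5-(methoxymethoxy)benzene F1.
- Separately, 12 is deprotonated (n-BuLi, THF, −78 °C) to lithium (4-methoxyphenyl)acetylide F2. This is acylated with N-methoxy-N-methylcarbamoyl chloride to the Weinreb amide N-methoxy-3-(4-methoxyphenyl)-N-methylprop-2-ynamide F3.
- Iodine–magnesium exchange on F1 (iPrMgCl·LiCl, THF, −20 °C) gives the arylmagnesium chloride F4. It adds once to F3 and, after work-up, gives the MOM-protected ynone F5.
- Catalytic HCl in MeOH removes the acetal to give 14, and Et2NH in EtOH closes it through 15 to 16.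

Step 8. The lithiated pyranone may open by β-elimination of the ring phenoxide. A benzylic CH2 may be deprotonated in competition, or the boronate may protodeboronate before oxidation. The fallback uses electrophilic oxygen transfer instead of deprotonation. It sets out from 16 and comes back at 19. Dimethyldioxirane (acetone–CH2Cl2, 0 °C) epoxidises the C2=C3 bond to racemic 5,7-bis(benzyloxy)-2,3-epoxy-6,8,4'-trimethoxyflavanone F6. Catalytic p-TsOH in CH2Cl2 opens the oxirane at C2, where the cation is stabilised by O1 and the anisyl ring, and loss of H3 gives 19.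

Step 6. The very electron-rich phenol may be oxidised (oxidative demethylation) in competition with C–I bond formation, or iodine may be lost under acid during isolation. The fallback uses directed ortho-metalation instead of electrophilic substitution. It sets out from 10 and comes back at 11. MOMCl and iPr2NEt give 1,3-bis(benzyloxy)-2,4-dimethoxy-5-(methoxymethoxy)benzene F7. n-BuLi (THF, −78 → −20 °C) removes the only ring proton, which is flanked by two coordinating oxygens, to give the aryllithium F8. Iodine converts it into the MOM-protected iodide F1, and catalytic HCl in MeOH at rt releases 11.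

Further compounds
F1 | step 7 | 1,3-bis(benzyloxy)-4-iodo-2,6-dimethoxy-5-(methoxymethoxy)benzene | COCOc1c(I)c(OCc2ccccc2)c(OC)c(OCc2ccccc2)c1OC
F2 | step 7 | lithium (4-methoxyphenyl)acetylide | [Li]C#Cc1ccc(OC)cc1
F3 | step 7 | N-methoxy-3-(4-methoxyphenyl)-N-methylprop-2-ynamide | CON(C)C(=O)C#Cc1ccc(OC)cc1
F4 | step 7 | [2,4-bis(benzyloxy)-3,5-dimethoxy-6-(methoxymethoxy)phenyl]magnesium chloride | COCOc1c([Mg]Cl)c(OCc2ccccc2)c(OC)c(OCc2ccccc2)c1OC
F5 | step 7 | 1-[2,4-bis(benzyloxy)-3,5-dimethoxy-6-(methoxymethoxy)phenyl]-3-(4-methoxyphenyl)prop-2-yn-1-one | COCOc1c(OC)c(OCc2ccccc2)c(OC)c(OCc2ccccc2)c1C(=O)C#Cc1ccc(OC)cc1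
F6 | step 8 | 5,7-bis(benzyloxy)-2,3-epoxy-6,8,4'-trimethoxyflavanone (racemic, cis-fused oxirane, one enantiomer drawn) | COc1ccc(cc1)[C@]12O[C@H]1C(=O)c1c(O2)c(OC)c(OCc2ccccc2)c(OC)c1OCc1ccccc1
F7 | step 6 | 1,3-bis(benzyloxy)-2,4-dimethoxy-5-(methoxymethoxy)benzene | COCOc1cc(OCc2ccccc2)c(OC)c(OCc2ccccc2)c1OC
F8 | step 6 | [2,4-bis(benzyloxy)-3,5-dimethoxy-6-(methoxymethoxy)phenyl]lithium | COCOc1c([Li])c(OCc2ccccc2)c(OC)c(OCc2ccccc2)c1OC
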